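## Retrosynthetic overview

- The target is the C8 (S)-3-hydroxy-2-methylpropanoate of a 1(10)-cis, 4,5-trans 6,12-germacranolide (ring C1–C10, lactone C11–C13, C14 methyl, C15 CH2OH).
- Late stage: desilylation ⇐ Z-selective ring-closing metathesis at C1=C10 (ten-membered ring) ⇐ acylation of C8–OH with the silyl-protected (S)-hydroxy acid.
- Key disconnection: the α-methylene-γ-lactone is cut at O–C6 and C7–C11, giving an acyclic (4-trans,6-cis) C4=C5–C6=C7 dienol and 2-bromoacrylic acid. A palladium-catalysed [3+2] diene heteroannulation joins them, sets C6 and C7 and delivers the exocyclic methylene directly.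
- Enabling feature: the lactone carbinol carbon C6 is allylic to the ring olefin C4=C5 and C7 is its neighbour. The unit C7–C6(O)–C5=C4 is therefore the 1,2-carbo-oxygenation product of a conjugated diene through a C6–C5–C4 π-allyl, and the C8 carbinol next to C7 controls the face.
- The dienol comes from Sonogashira coupling of a Z-vinyl iodide with an (S)-propargylic alcohol, then cis-semihydrogenation. Ring order: γ-lactone first (step 7), ten-membered carbocycle second (step 11).

Key step: step 7

Remark: in the numbering above the target SMILES is read as 6R,7R,8S,2'S, with a cis (Z) C1=C10 olefin and a trans-in-ring C4=C5 olefin (Z by CIP because of the CH2OH group), i.e. a trans-fused lactone.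

## Route

Step 1
Reactants: 1 prop-2-yn-1-ol; 2 (2E)-5-bromopent-2-ene
Product: 5 (2Z)-3-iodo-2-[(3E)-pent-3-en-1-yl]prop-2-en-1-ol, via pent-3-enylmagnesium bromide 3 (not isolated), via bromomagnesium alkenyl alkoxide 4 (not isolated)
Conditions: 2, Mg turnings, THF, rt; then 1 (0.4 equiv relative to 3), CuI (10 mol %), Et2O–THF, 0 °C to reflux; I2, −40 to 0 °C; 1 M HCl work-up
Reagents that add atoms: iodine, II
Why: The copper-catalysed carbomagnesiation of the magnesium alkoxide of propargyl alcohol is an anti addition that puts the pentenyl group on C2 and magnesium on C3 cis to the CH2O arm (alkoxide chelate), and iodinolysis of the C–Mg bond with retention should give the Z-iodide; no stereocentre is formed.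

Step 2
Reactants: 5 (2Z)-3-iodo-2-[(3E)-pent-3-en-1-yl]prop-2-en-1-ol
Product: 6 tert-butyl{[(2Z)-3-iodo-2-[(3E)-pent-3-en-1-yl]prop-2-en-1-yl]oxy}dimethylsilane
Conditions: TBSCl, imidazole, DMF, 0 °C to rt
Reagents that add atoms: tert-butyldimethylsilyl chloride, CC(C)(C)[Si](C)(C)Cl
Why: Standard silylation of a primary alcohol should protect the future C15 oxygen without touching the vinyl iodide.

Step 3
Reactants: 7 3-(trimethylsilyl)prop-2-ynal; 8 tributyl(2-methylprop-2-en-1-yl)stannane
Product: 9 (3S)-5-methyl-1-(trimethylsilyl)hex-5-en-1-yn-3-ol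
Conditions: (S)-BINOL (20 mol %), Ti(OiPr)4 (10 mol %), 4 Å MS, CH2Cl2, −20 °C; aq NaHCO3
Reagents that add atoms: none
Why: Keck asymmetric allylation, in which the BINOL–titanium Lewis acid activates the ynal and the methallylstannane adds through an open transition state to the si face dictated by (S)-BINOL, should set the carbinol centre (the future C8) as S.

Step 4
Reactants: 9 (3S)-5-methyl-1-(trimethylsilyl)hex-5-en-1-yn-3-ol
Product: 10 (3S)-5-methylhex-5-en-1-yn-3-ol
Conditions: K2CO3 (cat.), MeOH, 0 °C to rt
Reagents that add atoms: none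
Why: Methoxide-mediated protodesilylation cleaves only the C(sp)–Si bond and leaves the carbinol stereocentre untouched.

Step 5
Reactants: 6 tert-butyl{[(2Z)-3-iodo-2-[(3E)-pent-3-en-1-yl]prop-2-en-1-yl]oxy}dimethylsilane; 10 (3S)-5-methylhex-5-en-1-yn-3-ol
Product: 11 (4S,7Z,11E)-8-{[(tert-butyldimethylsilyl)oxy]methyl}-2-methyltrideca-1,7,11-trien-5-yn-4-ol
Conditions: Pd(PPh3)2Cl2 (5 mol %), CuI (10 mol %), Et3N, THF, rt
Reagents that add atoms: none
Why: Sonogashira coupling of the terminal alkyne with the vinyl iodide proceeds with retention of olefin geometry and tolerates the free propargylic alcohol.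

Step 6
Reactants: 11 (4S,7Z,11E)-8-{[(tert-butyldimethylsilyl)oxy]methyl}-2-methyltrideca-1,7,11-trien-5-yn-4-ol
Product: 12 (4S,5Z,7Z,11E)-8-{[(tert-butyldimethylsilyl)oxy]methyl}-2-methyltrideca-1,5,7,11-tetraen-4-ol
Conditions: H2 (1 atm), Pd on CaCO3 poisoned with Pb(OAc)2 (Lindlar catalyst), quinoline, EtOAc–hexane, rt, stopped after 1 equiv H2
Reagents that add atoms: none
Why: Lindlar semihydrogenation adds H2 syn to the alkyne only, which should give the cis C6=C7 olefin of the conjugated diene while the poisoned catalyst leaves the other olefins alone.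

Step 7
Reactants: 12 (4S,5Z,7Z,11E)-8-{[(tert-butyldimethylsilyl)oxy]methyl}-2-methyltrideca-1,5,7,11-tetraen-4-ol; 13 2-bromoprop-2-enoic acid
Product: 14 (4R,5R)-5-[(1Z,5E)-2-{[(tert-butyldimethylsilyl)oxy]methyl}hepta-1,5-dien-1-yl]-4-[(1S)-1-hydroxy-3-methylbut-3-en-1-yl]-3-methylideneoxolan-2-one
Conditions: 13 (1.5 equiv), Pd(OAc)2 (10 mol %), P(2-furyl)3 (20 mol %), NaHCO3 (3 equiv), n-Bu4NCl (1 equiv), DMF, 60 °C
Reagents that add atoms: none
Why: Zerovalent palladium (formed from Pd(OAc)2 and the phosphine) inserts into the C–Br bond of 13, the 1-carboxyvinylpalladium species adds syn across the C6=C7 end of the diene with carbon going to the less substituted terminus C7, and the carboxylate then attacks the C6 terminus of the resulting C6–C5–C4 π-allylpalladium intermediate, releasing zerovalent palladium and HBr (taken up by NaHCO3). The closest known reaction type is the Larock-type palladium-catalysed heteroannulation of 1,3-dienes by aryl or vinylic halides that carry a carboxylic acid, a formal [3+2] route to γ-lactones. The only ring that closes is the γ-lactone, by 5-exo attack of the carboxylate oxygen on the allyl terminus C6 (attack at C4 would need a seven-membered ring and a fully substituted centre). C7 is set in the carbopalladation: allylic 1,3-strain in the Z-allylic alcohol holds the C8–H bond in the plane of the C6=C7 bond, and the vinylpalladium adds to the face that carries the small, palladium-coordinating hydroxyl group and is remote from the methallyl branch, which gives 7R next to 8S. C6 is set in the C–O bond formation: the carboxylate, a stabilised oxygen nucleophile, attacks the chloride-ligated π-allyl on the face opposite to palladium, so the cis C6=C7 unit is turned into the trans-4,5-disubstituted lactone (6R), which should also be the thermodynamically preferred diastereomer. The step needs regio- and chemoselectivity, secured by the fully substituted C4 terminus (never attacked, so the C4=C5 geometry is kept) and by the two remaining olefins being 1,1-disubstituted and internal, both poor acceptors for intermolecular carbopalladation.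

Step 8
Reactants: 15 methyl (2S)-3-hydroxy-2-methylpropanoate
Product: 16 methyl (2S)-3-[(tert-butyldimethylsilyl)oxy]-2-methylpropanoate
Conditions: TBSCl, imidazole, CH2Cl2, 0 °C to rt
Reagents that add atoms: tert-butyldimethylsilyl chloride, CC(C)(C)[Si](C)(C)Cl
Why: Standard silylation of the primary alcohol leaves the α-stereocentre untouched.

Step 9
Reactants: 16 methyl (2S)-3-[(tert-butyldimethylsilyl)oxy]-2-methylpropanoate
Product: 17 (2S)-3-[(tert-butyldimethylsilyl)oxy]-2-methylpropanoic acid
Conditions: LiOH·H2O, THF–MeOH–H2O, 0 °C; 1 M HCl to pH 4 at 0 °C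
Reagents that add atoms: lithium hydroxide, [Li+].[OH-]
Why: Saponification at 0 °C cleaves the methyl ester by acyl–oxygen fission without enolising the α-centre and without loss of the primary silyl ether.

Step 10
Reactants: 14 (4R,5R)-5-[(1Z,5E)-2-{[(tert-butyldimethylsilyl)oxy]methyl}hepta-1,5-dien-1-yl]-4-[(1S)-1-hydroxy-3-methylbut-3-en-1-yl]-3-methylideneoxolan-2-one; 17 (2S)-3-[(tert-butyldimethylsilyl)oxy]-2-methylpropanoic acid
Product: 19 (1S)-1-[(2R,3R)-2-[(1Z,5E)-2-{[(tert-butyldimethylsilyl)oxy]methyl}hepta-1,5-dien-1-yl]-4-methylidene-5-oxooxolan-3-yl]-3-methylbut-3-en-1-yl (2S)-3-[(tert-butyldimethylsilyl)oxy]-2-methylpropanoate, via mixed anhydride 18 (not isolated)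
Conditions: 17, 2,4,6-trichlorobenzoyl chloride, Et3N, THF, rt; then 14, DMAP, toluene, rt
Reagents that add atoms: none
Why: Yamaguchi esterification acylates the hindered secondary C8 hydroxyl at oxygen, so C8 keeps its configuration, and the mild conditions should not epimerise the α-centre of the acid or move the lactone.

Step 11
Reactants: 19 (1S)-1-[(2R,3R)-2-[(1Z,5E)-2-{[(tert-butyldimethylsilyl)oxy]methyl}hepta-1,5-dien-1-yl]-4-methylidene-5-oxooxolan-3-yl]-3-methylbut-3-en-1-yl (2S)-3-[(tert-butyldimethylsilyl)oxy]-2-methylpropanoate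
Product: 20 (3aR,4S,6Z,10Z,11aR)-10-{[(tert-butyldimethylsilyl)oxy]methyl}-6-methyl-3-methylidene-2-oxo-2,3,3a,4,5,8,9,11a-octahydrocyclodeca[b]furan-4-yl (2S)-3-[(tert-butyldimethylsilyl)oxy]-2-methylpropanoate
Conditions: second-generation Grubbs catalyst (H2IMes)(PCy3)Cl2Ru=CHPh (10 mol %), 1,4-benzoquinone (20 mol %), toluene (1 mM), 80 °C
Reagents that add atoms: none
Why: Ring-closing metathesis should start at the propenyl end and close onto the methallyl olefin with loss of propene, the trans-fused lactone holding the two chains close, and the cis (Z) C1=C10 olefin is expected as the less strained geometry of a ten-membered ring that already holds one trans olefin, while the α-methylene lactone and the trisubstituted C4=C5 olefin are poor metathesis partners.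

Step 12
Reactants: 20 (3aR,4S,6Z,10Z,11aR)-10-{[(tert-butyldimethylsilyl)oxy]methyl}-6-methyl-3-methylidene-2-oxo-2,3,3a,4,5,8,9,11a-octahydrocyclodeca[b]furan-4-yl (2S)-3-[(tert-butyldimethylsilyl)oxy]-2-methylpropanoate
Product: 21 (3aR,4S,6Z,10Z,11aR)-10-(hydroxymethyl)-6-methyl-3-methylidene-2-oxo-2,3,3a,4,5,8,9,11a-octahydrocyclodeca[b]furan-4-yl (2S)-3-hydroxy-2-methylpropanoate
Conditions: HF·pyridine, pyridine, THF, 0 °C to rt
Reagents that add atoms: none
Why: Buffered HF·pyridine should cleave both primary silyl ethers without acyl migration, lactone opening or conjugate addition to the α-methylene lactone.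

## Compound list

1 | prop-2-yn-1-ol | C#CCO | starting material
2 | (2E)-5-bromopent-2-ene | C/C=C/CCBr | starting material
3 | (3E)-pent-3-en-1-ylmagnesium bromide | C/C=C/CC[Mg]Br | intermediate
4 | bromomagnesium (2Z)-3-(bromomagnesio)-2-[(3E)-pent-3-en-1-yl]prop-2-en-1-olate | Br[Mg]/C=C(\CO[Mg]Br)CC/C=C/C | intermediate
5 | (2Z)-3-iodo-2-[(3E)-pent-3-en-1-yl]prop-2-en-1-ol | I/C=C(\CO)CC/C=C/C | intermediate
6 | tert-butyl{[(2Z)-3-iodo-2-[(3E)-pent-3-en-1-yl]prop-2-en-1-yl]oxy}dimethylsilane | I/C=C(\CO[Si](C)(C)C(C)(C)C)CC/C=C/C | intermediate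
7 | 3-(trimethylsilyl)prop-2-ynal | C[Si](C)(C)C#CC=O | starting material
8 | tributyl(2-methylprop-2-en-1-yl)stannane | C=C(C)C[Sn](CCCC)(CCCC)CCCC | starting material
9 | (3S)-5-methyl-1-(trimethylsilyl)hex-5-en-1-yn-3-ol | C=C(C)C[C@H](O)C#C[Si](C)(C)C | intermediate
10 | (3S)-5-methylhex-5-en-1-yn-3-ol | C=C(C)C[C@H](O)C#C | intermediate
11 | (4S,7Z,11E)-8-{[(tert-butyldimethylsilyl)oxy]methyl}-2-methyltrideca-1,7,11-trien-5-yn-4-ol | C=C(C)C[C@H](O)C#C\C=C(/CO[Si](C)(C)C(C)(C)C)CC/C=C/C | intermediate
12 | (4S,5Z,7Z,11E)-8-{[(tert-butyldimethylsilyl)oxy]methyl}-2-methyltrideca-1,5,7,11-tetraen-4-ol | C=C(C)C[C@H](O)/C=C\C=C(/CO[Si](C)(C)C(C)(C)C)CC/C=C/C | intermediate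
13 | 2-bromoprop-2-enoic acid | C=C(Br)C(=O)O | starting material
14 | (4R,5R)-5-[(1Z,5E)-2-{[(tert-butyldimethylsilyl)oxy]methyl}hepta-1,5-dien-1-yl]-4-[(1S)-1-hydroxy-3-methylbut-3-en-1-yl]-3-methylideneoxolan-2-one | C=C1C(=O)O[C@H](/C=C(\CO[Si](C)(C)C(C)(C)C)CC/C=C/C)[C@H]1[C@@H](O)CC(C)=C | intermediate
15 | methyl (2S)-3-hydroxy-2-methylpropanoate | COC(=O)[C@@H](C)CO | starting material
16 | methyl (2S)-3-[(tert-butyldimethylsilyl)oxy]-2-methylpropanoate | COC(=O)[C@@H](C)CO[Si](C)(C)C(C)(C)C | intermediate
17 | (2S)-3-[(tert-butyldimethylsilyl)oxy]-2-methylpropanoic acid | OC(=O)[C@@H](C)CO[Si](C)(C)C(C)(C)C | intermediate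
18 | (2S)-3-[(tert-butyldimethylsilyl)oxy]-2-methylpropanoic 2,4,6-trichlorobenzoic anhydride | O=C(OC(=O)c1c(Cl)cc(Cl)cc1Cl)[C@@H](C)CO[Si](C)(C)C(C)(C)C | intermediate
19 | (1S)-1-[(2R,3R)-2-[(1Z,5E)-2-{[(tert-butyldimethylsilyl)oxy]methyl}hepta-1,5-dien-1-yl]-4-methylidene-5-oxooxolan-3-yl]-3-methylbut-3-en-1-yl (2S)-3-[(tert-butyldimethylsilyl)oxy]-2-methylpropanoate | C=C1C(=O)O[C@H](/C=C(\CO[Si](C)(C)C(C)(C)C)CC/C=C/C)[C@H]1[C@@H](OC(=O)[C@@H](C)CO[Si](C)(C)C(C)(C)C)CC(C)=C | intermediate
20 | (3aR,4S,6Z,10Z,11aR)-10-{[(tert-butyldimethylsilyl)oxy]methyl}-6-methyl-3-methylidene-2-oxo-2,3,3a,4,5,8,9,11a-octahydrocyclodeca[b]furan-4-yl (2S)-3-[(tert-butyldimethylsilyl)oxy]-2-methylpropanoate | C=C1C(=O)O[C@@H]2/C=C(\CO[Si](C)(C)C(C)(C)C)CC/C=C(/C)C[C@H](OC(=O)[C@@H](C)CO[Si](C)(C)C(C)(C)C)[C@@H]12 | intermediate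
21 | (3aR,4S,6Z,10Z,11aR)-10-(hydroxymethyl)-6-methyl-3-methylidene-2-oxo-2,3,3a,4,5,8,9,11a-octahydrocyclodeca[b]furan-4-yl (2S)-3-hydroxy-2-methylpropanoate | C=C1C(=O)O[C@@H]2/C=C(\CO)CC/C=C(/C)C[C@H](OC(=O)[C@@H](C)CO)[C@@H]12 | target

## Step count and risks

Total step count: 12. Longest linear sequence: 8 steps (steps 1, 2, 5, 6, 7, 10, 11, 12).

Steps most likely to fail:

1. Step 7. The carbopalladation may take place on the wrong face of C7, the C–O bond may form on the palladium side (giving the cis-lactone), β-hydride elimination may give Heck-type trienes, or the lactone may migrate to the C8 oxygen under base. The fallback is a radical–polar crossover annulation that sets out from 12 and comes back at 14. Mn(OAc)3·2H2O and Cu(OAc)2 with malonic acid in AcOH–MeCN at 25–40 °C should add the malonyl radical to C7 of the diene under the same allylic-strain control, oxidise the C6–C5–C4 allyl radical and close the lactone at C6 to give the α-carboxy lactone F1 (mixture at the carboxyl-bearing carbon). Decarboxylative Mannich methylenation (aqueous formaldehyde, Et2NH, then NaOAc–AcOH with warming) would then give 14.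

2. Step 11. Oligomerisation may win over closure of the strained ten-membered ring, the trans C1=C10 olefin may form alongside the cis one, or the ruthenium carbene may engage the α-methylene lactone. The fallback forms the carbocycle before the lactone; it sets out from 12 and comes back at 20. Ring-closing metathesis of 12 with the same catalyst under high dilution should give the ten-membered trienol F2, whose internal conjugated diene is a poor metathesis partner. The heteroannulation of step 7 with 13 on this ring would give the macrocyclic hydroxy lactone F3, and Yamaguchi acylation with 17 (through 18) would give 20.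

3. Step 3. Facial discrimination on the slim alkynyl aldehyde may be incomplete (low enantiomeric purity carried through the whole route), or catalyst turnover may be slow. The fallback sets the centre by reduction instead of addition; it sets out from 7 and comes back at 9. Addition of 2-methylallylmagnesium chloride to 7 (THF, −78 °C) would give the racemic alcohol F4, Dess–Martin periodinane would give the ynone F5, and Noyori asymmetric transfer hydrogenation with RuCl[(S,S)-TsDPEN](p-cymene) in i-PrOH should return the (S)-alcohol 9.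

## Further compounds

F1 | step 7 | (4R,5R)-5-[(1Z,5E)-2-{[(tert-butyldimethylsilyl)oxy]methyl}hepta-1,5-dien-1-yl]-4-[(1S)-1-hydroxy-3-methylbut-3-en-1-yl]-2-oxooxolane-3-carboxylic acid | OC(=O)C1C(=O)O[C@H](/C=C(\CO[Si](C)(C)C(C)(C)C)CC/C=C/C)[C@H]1[C@@H](O)CC(C)=C
F2 | step 11 | (1S,2Z,4Z,8Z)-5-{[(tert-butyldimethylsilyl)oxy]methyl}-9-methylcyclodeca-2,4,8-trien-1-ol | C1/C=C(C)\C[C@H](O)/C=C\C=C(/CO[Si](C)(C)C(C)(C)C)C1
F3 | step 11 | (3aR,4S,6Z,10Z,11aR)-10-{[(tert-butyldimethylsilyl)oxy]methyl}-4-hydroxy-6-methyl-3-methylidene-3a,4,5,8,9,11a-hexahydrocyclodeca[b]furan-2(3H)-one | C=C1C(=O)O[C@@H]2/C=C(\CO[Si](C)(C)C(C)(C)C)CC/C=C(/C)C[C@H](O)[C@@H]12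
F4 | step 3 | rac-5-methyl-1-(trimethylsilyl)hex-5-en-1-yn-3-ol | C=C(C)CC(O)C#C[Si](C)(C)C
F5 | step 3 | 5-methyl-1-(trimethylsilyl)hex-5-en-1-yn-3-one | C=C(C)CC(=O)C#C[Si](C)(C)C
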